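**Strategy.** The cyclohexane ring is closed late at C4′–C5′, the bond between the chlorine-bearing quaternary carbon and the adjacent ring CH2, by a bromonium carbocyclisation. The feature exploited is that in the cyclohexane ring the equatorial C3′–Br bond lies antiperiplanar to this ring bond while the C4′ chlorine is equatorial and trans to bromine: the pattern left by anti addition of bromine and carbon across an (E)-2-chloroalkene. The precursor is acyclic at this ring: the bromo-oxane carries on C1′ a (Z)-vinylsilane and the Br2 adduct of the chloroalkene; ionisation gives an α-chloro bromonium ion that the vinylsilane traps, setting C3′, C4′ and the ring in one operation.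

Key step: step 12

Remark: primed locants are those of the 3-bromo-4-chloro-4-methylcyclohexyl ring (C1′ on the oxane); bromide 4 is made because commercial 1,3-dichlorobut-2-ene is taken to be mainly the (Z)-isomer, which would give the wrong C4′ epimer.

Step 1
Reactants: 1 but-2-yn-1-ol
Product: 3 (2E)-3-chlorobut-2-en-1-ol, via alkenylzirconocene 2 (not isolated)
Conditions: Cp2Zr(H)Cl (2.2 equiv), THF, 23 °C; then N-chlorosuccinimide, 0 °C
Reagents that add atoms: N-chlorosuccinimide, O=C1CCC(=O)N1Cl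
Why: hydrozirconation adds Zr–H syn with zirconium on the less hindered methyl-bearing alkyne carbon (the other terminus carries the bulky zirconium alkoxide), and chlorinolysis of the C–Zr bond with retention should give the (E)-chloroalkene, chlorine trans to CH2OH.

Step 2
Reactants: 3 (2E)-3-chlorobut-2-en-1-ol
Product: 4 (2E)-1-bromo-3-chlorobut-2-ene
Conditions: PBr3, Et2O, 0 °C
Reagents that add atoms: phosphorus tribromide, BrP(Br)Br
Why: SN2 conversion of the primary allylic alcohol into the bromide leaves the chloroalkene geometry untouched.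

Step 3
Reactants: 5 prop-2-yn-1-ol; 4 (2E)-1-bromo-3-chlorobut-2-ene
Product: 7 (2Z,5E)-6-chloro-2-methylhepta-2,5-dien-1-ol, via alkenylmagnesium alkoxide 6 (not isolated)
Conditions: MeMgBr (2.3 equiv), CuI (10 mol%), Et2O, −10 to 23 °C; then 4, −20 to 23 °C
Reagents that add atoms: methylmagnesium bromide, C[Mg]Br
Why: copper-catalysed anti-carbomagnesiation of the propargylic alkoxide puts methyl on C2 and magnesium on C3 cis to the CH2O group, and copper-mediated SN2 allylation with retention should give the (2Z)-alkene; the alkenyl chloride is inert.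

Step 4
Reactants: 7 (2Z,5E)-6-chloro-2-methylhepta-2,5-dien-1-ol
Product: 8 [(2S,3R)-3-[(2E)-3-chlorobut-2-en-1-yl]-2-methyloxiran-2-yl]methanol
Conditions: Ti(OiPr)4, L-(+)-diethyl tartrate, t-BuOOH, 4 Å molecular sieves, CH2Cl2, −20 °C
Reagents that add atoms: tert-butyl hydroperoxide, CC(C)(C)OO
Why: Sharpless asymmetric epoxidation of the allylic alcohol with L-(+)-tartrate should give the (2S,3R)-epoxide, C2 being the future quaternary oxane carbon; the electron-poor chloroalkene is not touched.

Step 5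
Reactants: 8 [(2S,3R)-3-[(2E)-3-chlorobut-2-en-1-yl]-2-methyloxiran-2-yl]methanol; 9 ethynyltrimethylsilane
Product: 10 (2R,3R,5E)-6-chloro-2-methyl-3-[(trimethylsilyl)ethynyl]hept-5-ene-1,2-diol
Conditions: 9, n-BuLi, toluene, 0 °C; Et2AlCl; then 8, 0 to 23 °C
Reagents that add atoms: none
Why: the alkynylalane bound to the alkoxide opens the 2,3-epoxy alcohol at C3 (C2 is fully substituted) with inversion, which sets the future C1′ stereocentre and leaves the tertiary alcohol.

Step 6
Reactants: 10 (2R,3R,5E)-6-chloro-2-methyl-3-[(trimethylsilyl)ethynyl]hept-5-ene-1,2-diol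
Product: 11 (2R,3R,5E)-6-chloro-2-hydroxy-2-methyl-3-[(trimethylsilyl)ethynyl]hept-5-enal
Conditions: SO3·pyridine, DMSO, i-Pr2NEt, CH2Cl2, 0 °C
Reagents that add atoms: none
Why: Parikh–Doering oxidation takes only the primary alcohol, and the quaternary α-carbon cannot epimerise.

Step 7
Reactants: 11 (2R,3R,5E)-6-chloro-2-hydroxy-2-methyl-3-[(trimethylsilyl)ethynyl]hept-5-enal; 12 1-chloro-3-methylbut-2-ene
Product: 13 (5R,6R,7R,9E)-10-chloro-2,6-dimethyl-7-[(trimethylsilyl)ethynyl]undeca-2,9-diene-5,6-diol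
Conditions: 12 (2.4 equiv), BaI2, lithium biphenylide, THF, −78 °C; then 11, −78 °C
Reagents that add atoms: none
Why: allylic barium reagents add through their less substituted carbon, and Cram chelation of the barium alkoxide of the tertiary OH with the aldehyde oxygen directs attack anti to the large C3 substituent, which should give the (5R)-alcohol.

Step 8
Reactants: 13 (5R,6R,7R,9E)-10-chloro-2,6-dimethyl-7-[(trimethylsilyl)ethynyl]undeca-2,9-diene-5,6-diol
Product: 14 (5R,6R,7R,9E)-5-[(tert-butyldimethylsilyl)oxy]-10-chloro-2,6-dimethyl-7-[(trimethylsilyl)ethynyl]undeca-2,9-dien-6-ol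
Conditions: t-BuMe2SiOTf, 2,6-lutidine, CH2Cl2, −78 °C
Reagents that add atoms: tert-butyldimethylsilyl trifluoromethanesulfonate, CC(C)(C)[Si](C)(C)OS(=O)(=O)C(F)(F)F
Why: silylation picks the secondary over the hindered tertiary alcohol and gives a non-participating ether, so only the tertiary OH can attack the bromonium ion of the next step.

Step 9
Reactants: 14 (5R,6R,7R,9E)-5-[(tert-butyldimethylsilyl)oxy]-10-chloro-2,6-dimethyl-7-[(trimethylsilyl)ethynyl]undeca-2,9-dien-6-ol
Product: 15 tert-butyl{[(2R,3R,5R)-5-bromo-2-[(3R,5E)-6-chloro-1-(trimethylsilyl)hept-5-en-1-yn-3-yl]-2,6,6-trimethyloxan-3-yl]oxy}dimethylsilane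
Conditions: 2,4,4,6-tetrabromocyclohexa-2,5-dien-1-one (TBCO), MeNO2, 0 to 23 °C
Reagents that add atoms: 2,4,4,6-tetrabromocyclohexa-2,5-dien-1-one, O=C1C(Br)=CC(Br)(Br)C=C1Br
Why: bromoetherification, in which Br+ goes to the most electron-rich alkene and the tertiary OH opens the bromonium ion at the tertiary carbon (6-endo), so bromine anti to the new C–O bond ends equatorial and a chair with the large C2 substituent equatorial should set C5 as R; the tetrahydrofuran from 5-exo attack is the expected by-product.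

Step 10
Reactants: 15 tert-butyl{[(2R,3R,5R)-5-bromo-2-[(3R,5E)-6-chloro-1-(trimethylsilyl)hept-5-en-1-yn-3-yl]-2,6,6-trimethyloxan-3-yl]oxy}dimethylsilane
Product: 16 tert-butyl{[(2R,3R,5R)-5-bromo-2-[(3R,5S,6S)-5,6-dibromo-6-chloro-1-(trimethylsilyl)hept-1-yn-3-yl]-2,6,6-trimethyloxan-3-yl]oxy}dimethylsilane
Conditions: Br2 (1.0 equiv), CH2Cl2, −78 °C, dark
Reagents that add atoms: bromine, BrBr
Why: electrophilic anti addition of bromine to the chloroalkene, the only C=C bond left (the silylalkyne reacts far more slowly), stores the bromonium ion as a vicinal dibromide whose relative configuration at C5/C6 follows from the (E)-geometry; the (5R,6R) facial isomer should form alongside and is carried on.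

Step 11
Reactants: 16 tert-butyl{[(2R,3R,5R)-5-bromo-2-[(3R,5S,6S)-5,6-dibromo-6-chloro-1-(trimethylsilyl)hept-1-yn-3-yl]-2,6,6-trimethyloxan-3-yl]oxy}dimethylsilane
Product: 18 tert-butyl{[(2R,3R,5R)-5-bromo-2-[(1Z,3R,5S,6S)-5,6-dibromo-6-chloro-1-(trimethylsilyl)hept-1-en-3-yl]-2,6,6-trimethyloxan-3-yl]oxy}dimethylsilane, via alkenylborane 17 (not isolated)
Conditions: (c-C6H11)2BH, THF, 0 °C; then AcOH, 23 °C
Reagents that add atoms: none
Why: hydroboration of the silylalkyne is syn with boron on the silicon-bearing carbon, and protonolysis of the C–B bond with retention should give the (Z)-vinylsilane; alkyl halides and silyl ether are inert to the dialkylborane.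

Step 12
Reactants: 18 tert-butyl{[(2R,3R,5R)-5-bromo-2-[(1Z,3R,5S,6S)-5,6-dibromo-6-chloro-1-(trimethylsilyl)hept-1-en-3-yl]-2,6,6-trimethyloxan-3-yl]oxy}dimethylsilane
Product: 20 tert-butyl{[(2R,3R,5R)-5-bromo-2-[(1R,4S,5S)-5-bromo-4-chloro-4-methylcyclohex-2-en-1-yl]-2,6,6-trimethyloxan-3-yl]oxy}dimethylsilane, via bromonium ion 19 (not isolated)
Conditions: (CF3)2CHOH, 2,6-di-tert-butylpyridine, 0 to 23 °C
Reagents that add atoms: none
Why: Proposed new method: in the ionising, non-nucleophilic solvent the tertiary C–Br bond of 18 should leave with anchimeric help from the vicinal bromine to give the α-chloro bromonium ion 19, which the (Z)-vinylsilane attacks at the chlorine-bearing carbon through its silicon-bearing carbon before the β-silyl cation loses silicon to leave the cis ring alkene; the closest known reaction types are the bromonium cyclisation started by solvolysis of a vicinal bromochloride in this solvent and the vinylsilane-terminated cation–olefin cyclisation, neither shown for a chlorine-bearing cation. The six-membered ring closes 6-endo-trig at the vinylsilane (ipso attack, hence the (Z)-geometry) and at the more substituted carbon of the bromonium ion. C3′ keeps its bromine, which must lie anti to the new C4′–C5′ bond and so ends equatorial; C4′ is formed with overall retention (two inversions), so the (E)-geometry of the former chloroalkene puts chlorine equatorial and methyl axial; both are placed relative to C1′ by a chair transition state with the oxanyl group equatorial. The step needs the bromonium ion on one face only: the mismatched facial isomer cannot reach such a chair and should return to the matched one by bromide re-addition at C3′, the known interchange of vicinal dibromides through the ion pair. It also needs site selectivity, which the substrate secures because only the tertiary, chlorine-stabilised C–Br bond has an antiperiplanar bromine to assist its ionisation.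

Step 13
Reactants: 20 tert-butyl{[(2R,3R,5R)-5-bromo-2-[(1R,4S,5S)-5-bromo-4-chloro-4-methylcyclohex-2-en-1-yl]-2,6,6-trimethyloxan-3-yl]oxy}dimethylsilane
Product: 21 tert-butyl{[(2R,3R,5R)-5-bromo-2-[(1S,3S,4S)-3-bromo-4-chloro-4-methylcyclohexyl]-2,6,6-trimethyloxan-3-yl]oxy}dimethylsilane
Conditions: 2-nitrobenzenesulfonylhydrazide, Et3N, CH2Cl2, 23 °C
Reagents that add atoms: none
Why: diimide reduction delivers H2 syn to the unhindered cis-disubstituted ring alkene without touching C–Br or C–Cl bonds and creates no stereocentre.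

Step 14
Reactants: 21 tert-butyl{[(2R,3R,5R)-5-bromo-2-[(1S,3S,4S)-3-bromo-4-chloro-4-methylcyclohexyl]-2,6,6-trimethyloxan-3-yl]oxy}dimethylsilane
Product: 22 caespitol, (2R,3R,5R)-5-bromo-2-[(1S,3S,4S)-3-bromo-4-chloro-4-methylcyclohexyl]-2,6,6-trimethyloxan-3-ol
Conditions: HF·pyridine, THF, 0 to 23 °C
Reagents that add atoms: none
Why: fluoride-driven cleavage of the silyl ether under mildly acidic conditions frees the axial hydroxyl without a base that could eliminate HBr or HCl.

**Compound list**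

1 | but-2-yn-1-ol | CC#CCO | starting material
2 | alkenylzirconocene chloride from 1 (Zr on C3 cis to H, oxygen bound to a second Cp2ZrCl) | C/C(=C\CO[Zr](Cl)(C1C=CC=C1)C1C=CC=C1)[Zr](Cl)(C1C=CC=C1)C1C=CC=C1 | intermediate
3 | (2E)-3-chlorobut-2-en-1-ol | C/C(Cl)=C\CO | intermediate
4 | (2E)-1-bromo-3-chlorobut-2-ene | C/C(Cl)=C\CBr | intermediate
5 | prop-2-yn-1-ol | C#CCO | starting material
6 | (Z)-3-(bromomagnesio)-2-methylprop-2-en-1-olate, bromomagnesium salt | C/C(CO[Mg]Br)=C/[Mg]Br | intermediate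
7 | (2Z,5E)-6-chloro-2-methylhepta-2,5-dien-1-ol | OC/C(C)=C\C/C=C(\C)Cl | intermediate
8 | [(2S,3R)-3-[(2E)-3-chlorobut-2-en-1-yl]-2-methyloxiran-2-yl]methanol | OC[C@]1(C)O[C@@H]1C/C=C(\C)Cl | intermediate
9 | ethynyltrimethylsilane | C#C[Si](C)(C)C | starting material
10 | (2R,3R,5E)-6-chloro-2-methyl-3-[(trimethylsilyl)ethynyl]hept-5-ene-1,2-diol | OC[C@](C)(O)[C@@H](C#C[Si](C)(C)C)C/C=C(\C)Cl | intermediate
11 | (2R,3R,5E)-6-chloro-2-hydroxy-2-methyl-3-[(trimethylsilyl)ethynyl]hept-5-enal | O=C[C@](C)(O)[C@@H](C#C[Si](C)(C)C)C/C=C(\C)Cl | intermediate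
12 | 1-chloro-3-methylbut-2-ene | CC(C)=CCCl | starting material
13 | (5R,6R,7R,9E)-10-chloro-2,6-dimethyl-7-[(trimethylsilyl)ethynyl]undeca-2,9-diene-5,6-diol | CC(C)=CC[C@@H](O)[C@](C)(O)[C@@H](C#C[Si](C)(C)C)C/C=C(\C)Cl | intermediate
14 | (5R,6R,7R,9E)-5-[(tert-butyldimethylsilyl)oxy]-10-chloro-2,6-dimethyl-7-[(trimethylsilyl)ethynyl]undeca-2,9-dien-6-ol | CC(C)=CC[C@@H](O[Si](C)(C)C(C)(C)C)[C@](C)(O)[C@@H](C#C[Si](C)(C)C)C/C=C(\C)Cl | intermediate
15 | tert-butyl{[(2R,3R,5R)-5-bromo-2-[(3R,5E)-6-chloro-1-(trimethylsilyl)hept-5-en-1-yn-3-yl]-2,6,6-trimethyloxan-3-yl]oxy}dimethylsilane | CC1(C)O[C@](C)([C@@H](C#C[Si](C)(C)C)C/C=C(\C)Cl)[C@H](O[Si](C)(C)C(C)(C)C)C[C@H]1Br | intermediate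
16 | tert-butyl{[(2R,3R,5R)-5-bromo-2-[(3R,5S,6S)-5,6-dibromo-6-chloro-1-(trimethylsilyl)hept-1-yn-3-yl]-2,6,6-trimethyloxan-3-yl]oxy}dimethylsilane (matched facial isomer drawn) | CC1(C)O[C@](C)([C@@H](C#C[Si](C)(C)C)C[C@H](Br)[C@@](C)(Cl)Br)[C@H](O[Si](C)(C)C(C)(C)C)C[C@H]1Br | intermediate
17 | alkenylborane from 16: the alkyne turned into (Z)-CH=C(SiMe3)B(c-C6H11)2, other centres as in 16 | CC1(C)O[C@](C)([C@@H](/C=C(\[Si](C)(C)C)B(C2CCCCC2)C2CCCCC2)C[C@H](Br)[C@@](C)(Cl)Br)[C@H](O[Si](C)(C)C(C)(C)C)C[C@H]1Br | intermediate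
18 | tert-butyl{[(2R,3R,5R)-5-bromo-2-[(1Z,3R,5S,6S)-5,6-dibromo-6-chloro-1-(trimethylsilyl)hept-1-en-3-yl]-2,6,6-trimethyloxan-3-yl]oxy}dimethylsilane | CC1(C)O[C@](C)([C@@H](/C=C\[Si](C)(C)C)C[C@H](Br)[C@@](C)(Cl)Br)[C@H](O[Si](C)(C)C(C)(C)C)C[C@H]1Br | intermediate
19 | α-chloro bromonium (bromiranium) bromide from 18: Br+ bridges C5 and C6, C5 configuration of 18 kept, chlorine trans to the C4 chain | CC1(C)O[C@](C)([C@@H](/C=C\[Si](C)(C)C)C[C@@H]2[Br+][C@@]2(C)Cl)[C@H](O[Si](C)(C)C(C)(C)C)C[C@H]1Br.[Br-] | intermediate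
20 | tert-butyl{[(2R,3R,5R)-5-bromo-2-[(1R,4S,5S)-5-bromo-4-chloro-4-methylcyclohex-2-en-1-yl]-2,6,6-trimethyloxan-3-yl]oxy}dimethylsilane | CC1(C)O[C@](C)([C@H]2C=C[C@](C)(Cl)[C@@H](Br)C2)[C@H](O[Si](C)(C)C(C)(C)C)C[C@H]1Br | intermediate
21 | tert-butyl{[(2R,3R,5R)-5-bromo-2-[(1S,3S,4S)-3-bromo-4-chloro-4-methylcyclohexyl]-2,6,6-trimethyloxan-3-yl]oxy}dimethylsilane | CC1(C)O[C@](C)([C@H]2CC[C@](C)(Cl)[C@@H](Br)C2)[C@H](O[Si](C)(C)C(C)(C)C)C[C@H]1Br | intermediate
22 | caespitol, (2R,3R,5R)-5-bromo-2-[(1S,3S,4S)-3-bromo-4-chloro-4-methylcyclohexyl]-2,6,6-trimethyloxan-3-ol | CC1(C)O[C@](C)([C@H]2CC[C@](C)(Cl)[C@@H](Br)C2)[C@H](O)C[C@H]1Br | target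

**Total step count:** 14. **Longest linear sequence:** 14 steps, from but-2-yn-1-ol 1.

**Steps most likely to fail**

1. Step 12 (Proposed new method). The cation may form without the ring closing: it may lose HBr, be captured by the solvent or the oxane oxygen, or the vinylsilane may be protodesilylated; closure from the mismatched bromonium face would give the C3′,C4′-diastereomer. The fallback uses known chemistry: the same C4′–C5′ bond is closed by an intramolecular B-alkyl Suzuki–Miyaura coupling and the halogens are added to the ring alkene afterwards. It sets out from 5. Step 3 is run with commercial (Z)-1,3-dichlorobut-2-ene in place of 4 to give (2Z,5Z)-6-chloro-2-methylhepta-2,5-dien-1-ol F1. Step 4 then gives the epoxy alcohol F2, and opening with vinylmagnesium bromide and CuI in place of the alkynylalane gives the 3-vinyl diol F3. Steps 6 to 9 give in turn the aldehyde F4, the prenylated diol F5, the silyl ether F6 and the bromo-oxane F7. 9-BBN adds to the vinyl group to give the alkylborane F8, and Pd(OAc)2, SPhos and K3PO4 couple it with the (Z)-alkenyl chloride to give the 4-methylcyclohex-3-enyl oxane F9. Bromochlorination with N-bromosuccinimide and Et4NCl comes back to the route at 21. Ring-locked anti addition is expected to favour the trans-diaxial adduct, so 21 would have to be separated as the lesser isomer.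

2. Step 9. Opening of the bromonium ion may go 5-exo to the tetrahydrofuran instead of 6-endo, and facial selectivity at C5 may be poor. The fallback sets out from 14 and accepts the 5-exo closure: the oxolane F10, a tertiary bromide, is collected and isomerised with ZnBr2 in CH2Cl2. The ring oxygen displaces the tertiary bromide to give a bicyclic oxonium ion, and bromide returns at the secondary carbon with inversion; this is the known ring expansion of 2-(1-bromoalkyl)oxolanes to 3-bromo-oxanes. It comes back to the route at 15.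

3. Step 7. The allylic reagent may attack through its more substituted terminus (reverse prenylation), and chelation control at C5 may be lost. The fallback sets out from 11 and splits the step in two. Chelation-controlled allylation with allyltributylstannane and MgBr2·OEt2 in CH2Cl2 at −20 °C gives the homoallylic diol F11. Cross-metathesis with 2-methylbut-2-ene and the second-generation Grubbs catalyst then comes back to the route at 13.

**Further compounds**

F1 | step 12 | (2Z,5Z)-6-chloro-2-methylhepta-2,5-dien-1-ol | OC/C(C)=C\C/C=C(/C)Cl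
F2 | step 12 | [(2S,3R)-3-[(2Z)-3-chlorobut-2-en-1-yl]-2-methyloxiran-2-yl]methanol | OC[C@]1(C)O[C@@H]1C/C=C(/C)Cl
F3 | step 12 | (2R,3R,5Z)-6-chloro-3-ethenyl-2-methylhept-5-ene-1,2-diol | OC[C@](C)(O)[C@@H](C=C)C/C=C(/C)Cl
F4 | step 12 | (2R,3R,5Z)-6-chloro-3-ethenyl-2-hydroxy-2-methylhept-5-enal | O=C[C@](C)(O)[C@@H](C=C)C/C=C(/C)Cl
F5 | step 12 | (5R,6R,7R,9Z)-10-chloro-7-ethenyl-2,6-dimethylundeca-2,9-diene-5,6-diol | CC(C)=CC[C@@H](O)[C@](C)(O)[C@@H](C=C)C/C=C(/C)Cl
F6 | step 12 | (5R,6R,7R,9Z)-5-[(tert-butyldimethylsilyl)oxy]-10-chloro-7-ethenyl-2,6-dimethylundeca-2,9-dien-6-ol | CC(C)=CC[C@@H](O[Si](C)(C)C(C)(C)C)[C@](C)(O)[C@@H](C=C)C/C=C(/C)Cl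
F7 | step 12 | tert-butyl{[(2R,3R,5R)-5-bromo-2-[(3R,5Z)-6-chlorohepta-1,5-dien-3-yl]-2,6,6-trimethyloxan-3-yl]oxy}dimethylsilane | CC1(C)O[C@](C)([C@@H](C=C)C/C=C(/C)Cl)[C@H](O[Si](C)(C)C(C)(C)C)C[C@H]1Br
F8 | step 12 | B-alkyl-9-borabicyclo[3.3.1]nonane from F7 (boron on the terminal carbon of the former vinyl group) | CC1(C)O[C@](C)([C@@H](CCB2C3CCCC2CCC3)C/C=C(/C)Cl)[C@H](O[Si](C)(C)C(C)(C)C)C[C@H]1Br
F9 | step 12 | tert-butyl{[(2R,3R,5R)-5-bromo-2,6,6-trimethyl-2-[(1S)-4-methylcyclohex-3-en-1-yl]oxan-3-yl]oxy}dimethylsilane | CC1(C)O[C@](C)([C@H]2CCC(C)=CC2)[C@H](O[Si](C)(C)C(C)(C)C)C[C@H]1Br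
F10 | step 9 | tert-butyl{[(2R,3R,5S)-5-(2-bromopropan-2-yl)-2-[(3R,5E)-6-chloro-1-(trimethylsilyl)hept-5-en-1-yn-3-yl]-2-methyloxolan-3-yl]oxy}dimethylsilane | CC(C)(Br)[C@@H]1C[C@@H](O[Si](C)(C)C(C)(C)C)[C@@](C)([C@@H](C#C[Si](C)(C)C)C/C=C(\C)Cl)O1
F11 | step 7 | (2R,3R,4R,6E)-7-chloro-3-methyl-4-[(trimethylsilyl)ethynyl]-1-(prop-2-en-1-yl) analogue of 13: (4R,5R,6R,8E)-9-chloro-5-methyl-6-[(trimethylsilyl)ethynyl]deca-1,8-diene-4,5-diol | C=CC[C@@H](O)[C@](C)(O)[C@@H](C#C[Si](C)(C)C)C/C=C(\C)Cl
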